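The tetralone carbocycle C1–C2–C3–C4–C4a–C8a is fused to a benzene ring bearing para hydroxyls at C5 and C8, which is the aromatised tautomer of a p-benzoquinone cycloadduct. Everything therefore rests on cutting C4–C4a and C1–C8a together. In one operation, an oxazaborolidinium-catalysed Diels–Alder reaction of p-benzoquinone closes this ring, fixes the diaryl methine C4 as (R) and delivers C1 already oxygenated. Its precursor is a (1E,3E)-1-(4-benzyloxy-8-methoxynaphthalen-1-yl)-4-silyloxybutadiene, grown from a naphthaldehyde so that the crowded aryl–C4 bond is present from the start. Enolisation, alkene saturation, oxidation at C1 and debenzylation finish the synthesis.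

Key step: step 7

Assumption: the enantiomer of the oxazaborolidinium in step 7 is chosen to give the drawn configuration; the sense of induction is to be checked on the first adduct.

Step 1
Reactants: 1 1,5-dimethoxynaphthalene
Product: 2 4,8-dimethoxy-1-naphthaldehyde
Conditions: Cl2CHOMe, TiCl4, CH2Cl2, 0 °C to rt; then ice/aq. HCl
Reagents that add atoms: dichloromethyl methyl ether, COC(Cl)Cl (formyl carbon); water, O (carbonyl oxygen on hydrolysis)
Why: Rieche formylation should attack the electron-rich naphthalene para to a methoxy group (C4, equivalent to C8 by the twofold symmetry of 1), and the aldehyde introduced deactivates the ring against a second substitution.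

Step 2
Reactants: 2 4,8-dimethoxy-1-naphthaldehyde
Product: 4 4-(benzyloxy)-8-methoxy-1-naphthaldehyde, via sodium 4-formyl-5-methoxynaphthalen-1-olate 3 (not isolated)
Conditions: NaSEt, DMF, 110 °C; then BnBr (excess), rt, same flask
Reagents that add atoms: benzyl bromide, BrCc1ccccc1 (benzyl group); sodium ethanethiolate, CC[S-].[Na+] (sodium counter-ion of 3 only)
Why: SN2 demethylation by thiolate should be selective for the methoxy group para to the formyl group, because only that naphthoxide is a vinylogous carboxylate (the peri oxygen is not conjugated with the aldehyde) and the anion formed resists a second cleavage, after which Williamson benzylation of the naphthoxide follows in the same flask.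

Step 3
Reactants: 4 4-(benzyloxy)-8-methoxy-1-naphthaldehyde; 5 (methoxymethyl)triphenylphosphonium chloride
Product: 7 1-(benzyloxy)-5-methoxy-4-(2-methoxyethenyl)naphthalene (E/Z mixture), via (methoxymethylene)triphenylphosphorane 6 (not isolated)
Conditions: 5, KOtBu, THF, 0 °C; then 4, 0 °C to rt
Reagents that add atoms: none
Why: Wittig olefination with the reactive, non-stabilised methoxymethylene ylide should proceed even on this donor-deactivated, peri-hindered aldehyde, and the alkene geometry is irrelevant since both isomers hydrolyse to the same aldehyde.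

Step 4
Reactants: 7 1-(benzyloxy)-5-methoxy-4-(2-methoxyethenyl)naphthalene (E/Z mixture)
Product: 8 2-[4-(benzyloxy)-8-methoxynaphthalen-1-yl]acetaldehyde
Conditions: 2 M aq. HCl, THF, rt to 40 °C; crude aldehyde taken on at once
Reagents that add atoms: water, O (carbonyl oxygen)
Why: acid-catalysed enol ether hydrolysis (C-protonation, hydration of the oxocarbenium ion, loss of methanol) should unmask the homologated aldehyde while the aryl benzyl and methyl ethers stay intact.

Step 5
Reactants: 8 2-[4-(benzyloxy)-8-methoxynaphthalen-1-yl]acetaldehyde; 9 (triphenylphosphoranylidene)acetaldehyde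
Product: 10 (E)-4-[4-(benzyloxy)-8-methoxynaphthalen-1-yl]but-2-enal
Conditions: 9 (1.1 equiv), toluene, 70 °C
Reagents that add atoms: none
Why: Wittig olefination with the stabilised formylmethylene ylide should give the (E)-enal, and any drift of the double bond into conjugation with the arene would be harmless because both enal isomers lead to the same dienol ether in step 6.

Step 6
Reactants: 10 (E)-4-[4-(benzyloxy)-8-methoxynaphthalen-1-yl]but-2-enal
Product: 11 {[(1E,3E)-4-(4-benzyloxy-8-methoxynaphthalen-1-yl)buta-1,3-dien-1-yl]oxy}triisopropylsilane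
Conditions: iPr3SiOTf, Et3N, CH2Cl2, 0 °C to rt
Reagents that add atoms: triisopropylsilyl trifluoromethanesulfonate, CC(C)[Si](OS(=O)(=O)C(F)(F)F)(C(C)C)C(C)C
Why: soft enolisation (O-silylation of the carbonyl, then removal of the allylic and benzylic γ-hydrogen by Et3N) should give the linear dienol silyl ether, 1E from the s-trans enal and 3E as the favoured styrene geometry, with the bulky silyl group chosen for resistance to acid.

Step 7
Reactants: 11 {[(1E,3E)-4-(4-benzyloxy-8-methoxynaphthalen-1-yl)buta-1,3-dien-1-yl]oxy}triisopropylsilane; 12 p-benzoquinone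
Product: 13 (4aS,5S,8R,8aS)-5-[4-(benzyloxy)-8-methoxynaphthalen-1-yl]-8-[(triisopropylsilyl)oxy]-4a,5,8,8a-tetrahydronaphthalene-1,4-dione (all-cis endo adduct)
Conditions: 12 (1.3 equiv), 3,3-diphenyl-1-(o-tolyl)tetrahydro-1H,3H-pyrrolo[1,2-c][1,3,2]oxazaborole protonated with HN(SO2CF3)2 (20 mol%; the catalyst antipode that furnishes 13), CH2Cl2, −78 °C; Et3N quench, short filtration
Reagents that add atoms: none
Why: The N-protonated oxazaborolidine binds one quinone carbonyl at boron, which lowers the LUMO of the adjacent C=C and covers one of its faces, and the silyloxydiene adds to the open face in a concerted, asynchronous, suprafacial [4+2] cycloaddition whose more advanced bond joins the aryl-bearing diene terminus to the quinone carbon β to the bound carbonyl. The closest known reaction type is the oxazaborolidinium-catalysed enantioselective Diels–Alder reaction of 1,4-quinones with oxygenated dienes. The only ring closed, the six-membered carbocycle C5–C6–C7–C8–C8a–C4a that becomes the tetralone ring, is formed by intermolecular [4+2] annulation in which C5–C4a and C8–C8a are made together across one quinone C=C. The absolute configuration at C5 (the future C4) is set by the catalyst through the face it leaves open combined with the endo approach, while C4a/C8a are cis through suprafacial addition to the cis alkene, C8 is cis to C5 through the (E,E) diene geometry and the 4a,5 relation follows the endo rule. Face, endo and orientation selectivity are all needed, because with the symmetric quinone the two diene orientations on one face give antipodes; the silyloxy donor of the substrate polarises the diene so that its remote, aryl-bearing carbon carries the larger HOMO coefficient and pairs with the β-carbon of the activated enone, and secondary overlap with the quinone carbonyls, strengthened by the Lewis acid, favours endo. At −78 °C the cycloaddition is expected to outrun acid-induced desilylation of the diene.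

Step 8
Reactants: 13 (4aS,5S,8R,8aS)-5-[4-(benzyloxy)-8-methoxynaphthalen-1-yl]-8-[(triisopropylsilyl)oxy]-4a,5,8,8a-tetrahydronaphthalene-1,4-dione
Product: 15 (5R,8R)-1,4-bis(benzyloxy)-5-[4-(benzyloxy)-8-methoxynaphthalen-1-yl]-8-[(triisopropylsilyl)oxy]-5,8-dihydronaphthalene, via hydroquinone tautomer 14 (not isolated)
Conditions: BnBr, K2CO3, degassed DMF, 0 °C to rt, argon; product carried into step 9 without storage
Reagents that add atoms: benzyl bromide, BrCc1ccccc1
Why: base-mediated double enolisation (proton shifts from C4a and C8a) should aromatise the ene-dione to the hydroquinone far faster than silanolate is lost, and immediate Williamson O-benzylation leaves no free phenoxide beside the benzylic silyl ether, with C5 and C8 untouched.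

Step 9
Reactants: 15 (5R,8R)-1,4-bis(benzyloxy)-5-[4-(benzyloxy)-8-methoxynaphthalen-1-yl]-8-[(triisopropylsilyl)oxy]-5,8-dihydronaphthalene
Product: 16 (1R,4R)-5,8-bis(benzyloxy)-4-[4-(benzyloxy)-8-methoxynaphthalen-1-yl]-1-[(triisopropylsilyl)oxy]-1,2,3,4-tetrahydronaphthalene
Conditions: H2 (1 atm), RhCl(PPh3)3 (10 mol%), benzene/EtOH, rt
Reagents that add atoms: none
Why: homogeneous hydrogenation with RhCl(PPh3)3 should saturate the cis-disubstituted ring alkene without hydrogenolysis of benzyl ethers or of the benzylic C–O bond and with little double-bond migration, which removes the possibility of 1,4-elimination to a naphthalene.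

Step 10
Reactants: 16 (1R,4R)-5,8-bis(benzyloxy)-4-[4-(benzyloxy)-8-methoxynaphthalen-1-yl]-1-[(triisopropylsilyl)oxy]-1,2,3,4-tetrahydronaphthalene
Product: 17 (1R,4R)-5,8-bis(benzyloxy)-4-[4-(benzyloxy)-8-methoxynaphthalen-1-yl]-1,2,3,4-tetrahydronaphthalen-1-ol
Conditions: Bu4NF, THF, rt
Reagents that add atoms: none
Why: fluoride desilylation cleaves the Si–O bond under non-acidic conditions, so the electron-rich benzylic C–O bond is not ionised.

Step 11
Reactants: 17 (1R,4R)-5,8-bis(benzyloxy)-4-[4-(benzyloxy)-8-methoxynaphthalen-1-yl]-1,2,3,4-tetrahydronaphthalen-1-ol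
Product: 18 (4R)-5,8-bis(benzyloxy)-4-[4-(benzyloxy)-8-methoxynaphthalen-1-yl]-3,4-dihydronaphthalen-1(2H)-one
Conditions: Dess–Martin periodinane, NaHCO3, CH2Cl2, 0 °C to rt
Reagents that add atoms: none
Why: Dess–Martin oxidation (ligand exchange at iodine, then loss of the carbinol hydrogen) should convert the secondary benzylic alcohol into the aryl ketone under buffered conditions that leave the C4–H and the benzyl ethers alone, erasing the relay stereocentre as intended.

Step 12
Reactants: 18 (4R)-5,8-bis(benzyloxy)-4-[4-(benzyloxy)-8-methoxynaphthalen-1-yl]-3,4-dihydronaphthalen-1(2H)-one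
Product: 19 (4R)-5,8-dihydroxy-4-(4-hydroxy-8-methoxynaphthalen-1-yl)-3,4-dihydronaphthalen-1(2H)-one (target CNP0584478.2)
Conditions: H2 (1 atm), 10% Pd/C (palladium on carbon), EtOAc/MeOH, rt, stopped after uptake of 3 equiv, argon work-up
Reagents that add atoms: none
Why: catalytic hydrogenolysis should remove the three O-benzyl groups while the aryl methyl ether stays, the neutral medium leaves C4 untouched, and the hydroxyl freed at C8 is expected to hydrogen-bond the ketone and slow its reduction.

Compound list
1 | 1,5-dimethoxynaphthalene | COc1cccc2c(OC)cccc12 | starting material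
2 | 4,8-dimethoxy-1-naphthaldehyde | COc1cccc2c(OC)ccc(C=O)c12 | intermediate
3 | sodium 4-formyl-5-methoxynaphthalen-1-olate (formed in the flask) | COc1cccc2c([O-])ccc(C=O)c12.[Na+] | intermediate
4 | 4-(benzyloxy)-8-methoxy-1-naphthaldehyde | COc1cccc2c(OCc3ccccc3)ccc(C=O)c12 | intermediate
5 | (methoxymethyl)triphenylphosphonium chloride | COC[P+](c1ccccc1)(c1ccccc1)c1ccccc1.[Cl-] | starting material
6 | (methoxymethylene)triphenylphosphorane (formed in the flask) | COC=P(c1ccccc1)(c1ccccc1)c1ccccc1 | intermediate
7 | 1-(benzyloxy)-5-methoxy-4-(2-methoxyethenyl)naphthalene (E/Z mixture) | COc1cccc2c(OCc3ccccc3)ccc(C=COC)c12 | intermediate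
8 | 2-[4-(benzyloxy)-8-methoxynaphthalen-1-yl]acetaldehyde | COc1cccc2c(OCc3ccccc3)ccc(CC=O)c12 | intermediate
9 | (triphenylphosphoranylidene)acetaldehyde | O=CC=P(c1ccccc1)(c1ccccc1)c1ccccc1 | starting material
10 | (E)-4-[4-(benzyloxy)-8-methoxynaphthalen-1-yl]but-2-enal | COc1cccc2c(OCc3ccccc3)ccc(C/C=C/C=O)c12 | intermediate
11 | {[(1E,3E)-4-(4-benzyloxy-8-methoxynaphthalen-1-yl)buta-1,3-dien-1-yl]oxy}triisopropylsilane | COc1cccc2c(OCc3ccccc3)ccc(/C=C/C=C/O[Si](C(C)C)(C(C)C)C(C)C)c12 | intermediate
12 | p-benzoquinone | O=C1C=CC(=O)C=C1 | starting material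
13 | (4aS,5S,8R,8aS)-5-[4-(benzyloxy)-8-methoxynaphthalen-1-yl]-8-[(triisopropylsilyl)oxy]-4a,5,8,8a-tetrahydronaphthalene-1,4-dione | COc1cccc2c(OCc3ccccc3)ccc([C@H]3C=C[C@@H](O[Si](C(C)C)(C(C)C)C(C)C)[C@H]4C(=O)C=CC(=O)[C@@H]34)c12 | intermediate
14 | (5R,8R)-5-[4-(benzyloxy)-8-methoxynaphthalen-1-yl]-8-[(triisopropylsilyl)oxy]-5,8-dihydronaphthalene-1,4-diol (present as its potassium phenoxide in the flask) | COc1cccc2c(OCc3ccccc3)ccc([C@H]3C=C[C@@H](O[Si](C(C)C)(C(C)C)C(C)C)c4c(O)ccc(O)c43)c12 | intermediate
15 | (5R,8R)-1,4-bis(benzyloxy)-5-[4-(benzyloxy)-8-methoxynaphthalen-1-yl]-8-[(triisopropylsilyl)oxy]-5,8-dihydronaphthalene | COc1cccc2c(OCc3ccccc3)ccc([C@H]3C=C[C@@H](O[Si](C(C)C)(C(C)C)C(C)C)c4c(OCc5ccccc5)ccc(OCc5ccccc5)c43)c12 | intermediate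
16 | (1R,4R)-5,8-bis(benzyloxy)-4-[4-(benzyloxy)-8-methoxynaphthalen-1-yl]-1-[(triisopropylsilyl)oxy]-1,2,3,4-tetrahydronaphthalene | COc1cccc2c(OCc3ccccc3)ccc([C@H]3CC[C@@H](O[Si](C(C)C)(C(C)C)C(C)C)c4c(OCc5ccccc5)ccc(OCc5ccccc5)c43)c12 | intermediate
17 | (1R,4R)-5,8-bis(benzyloxy)-4-[4-(benzyloxy)-8-methoxynaphthalen-1-yl]-1,2,3,4-tetrahydronaphthalen-1-ol | COc1cccc2c(OCc3ccccc3)ccc([C@H]3CC[C@@H](O)c4c(OCc5ccccc5)ccc(OCc5ccccc5)c43)c12 | intermediate
18 | (4R)-5,8-bis(benzyloxy)-4-[4-(benzyloxy)-8-methoxynaphthalen-1-yl]-3,4-dihydronaphthalen-1(2H)-one | COc1cccc2c(OCc3ccccc3)ccc([C@H]3CCC(=O)c4c(OCc5ccccc5)ccc(OCc5ccccc5)c43)c12 | intermediate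
19 | (4R)-5,8-dihydroxy-4-(4-hydroxy-8-methoxynaphthalen-1-yl)-3,4-dihydronaphthalen-1(2H)-one | COc1cccc2c(O)ccc([C@H]3CCC(=O)c4c(O)ccc(O)c43)c12 | target

Total step count: 12
Longest linear sequence: 12 steps (1 to 19); compounds 5, 9 and 12 are bought.

Steps most likely to fail

Step 7. The strongly acidic boron catalyst may desilylate or polymerise the dienol silyl ether, or promote arylation of the quinone by the electron-rich naphthalene, before cycloaddition occurs. Incomplete control of face, endo approach or diene orientation would also erode the enantiomeric purity. Fallback: setting out from 11 and 12, the cycloaddition is run without catalyst (toluene, rt to 40 °C) and should give the racemic endo adduct F1. The conditions of steps 8 and 9 then lead through the racemic bis(benzyl) ether F2 to the racemic tetralin silyl ether F3. Its enantiomers are separated by preparative chromatography on a chiral stationary phase (amylose tris(3,5-dimethylphenylcarbamate), supercritical CO2/alcohol). The wanted antipode is 16, where the route is rejoined, and the mirror-image tetralin silyl ether F4 is set aside.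

Step 8. Silanolate may be lost by β-elimination from the enolate, or from the phenoxide by way of an ortho-quinone methide, ending in an aromatised naphthalene; the hydroquinone dianion may also be oxidised by air before it is alkylated. Fallback: setting out from 13, acylative trapping under weakly basic conditions (Ac2O, Et3N, catalytic 4-(dimethylamino)pyridine, CH2Cl2, 0 °C) should give the dihydronaphthalene diacetate F5, whose electron-poor ring carries no free phenoxide. Hydrogenation (H2, RhCl(PPh3)3) gives the tetralin diacetate F6, which can no longer aromatise. Methanolysis (K2CO3, degassed MeOH) frees the tetralin hydroquinone F7, and benzylation (BnBr, K2CO3, DMF) returns to the route at 16.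

Step 5. The enolisable arylacetaldehyde may condense with itself at the temperature the sluggish ylide needs, and the product enal may be olefinated a second time. Fallback: setting out from 8, a Horner–Wadsworth–Emmons reaction with triethyl phosphonoacetate (LiCl, iPr2NEt, MeCN, rt) should give the (E)-enoate ethyl ester F8. Reduction with iBu2AlH (CH2Cl2, −78 °C) gives the allylic alcohol F9, and oxidation with MnO2 (CH2Cl2, rt) returns to the route at 10.

Further compounds
F1 | step 7 | racemic all-cis endo adduct (13 together with its mirror image) | COc1cccc2c(OCc3ccccc3)ccc([C@H]3C=C[C@@H](O[Si](C(C)C)(C(C)C)C(C)C)[C@H]4C(=O)C=CC(=O)[C@@H]34)c12.COc1cccc2c(OCc3ccccc3)ccc([C@@H]3C=C[C@H](O[Si](C(C)C)(C(C)C)C(C)C)[C@@H]4C(=O)C=CC(=O)[C@H]34)c12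
F2 | step 7 | racemic cis-1,4-bis(benzyloxy)-5-aryl-8-silyloxy-5,8-dihydronaphthalene (15 together with its mirror image) | COc1cccc2c(OCc3ccccc3)ccc([C@H]3C=C[C@@H](O[Si](C(C)C)(C(C)C)C(C)C)c4c(OCc5ccccc5)ccc(OCc5ccccc5)c43)c12.COc1cccc2c(OCc3ccccc3)ccc([C@@H]3C=C[C@H](O[Si](C(C)C)(C(C)C)C(C)C)c4c(OCc5ccccc5)ccc(OCc5ccccc5)c43)c12
F3 | step 7 | racemic cis tetralin silyl ether (16 together with its mirror image) | COc1cccc2c(OCc3ccccc3)ccc([C@H]3CC[C@@H](O[Si](C(C)C)(C(C)C)C(C)C)c4c(OCc5ccccc5)ccc(OCc5ccccc5)c43)c12.COc1cccc2c(OCc3ccccc3)ccc([C@@H]3CC[C@H](O[Si](C(C)C)(C(C)C)C(C)C)c4c(OCc5ccccc5)ccc(OCc5ccccc5)c43)c12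
F4 | step 7 | (1S,4S)-5,8-bis(benzyloxy)-4-[4-(benzyloxy)-8-methoxynaphthalen-1-yl]-1-[(triisopropylsilyl)oxy]-1,2,3,4-tetrahydronaphthalene (mirror image of 16) | COc1cccc2c(OCc3ccccc3)ccc([C@@H]3CC[C@H](O[Si](C(C)C)(C(C)C)C(C)C)c4c(OCc5ccccc5)ccc(OCc5ccccc5)c43)c12
F5 | step 8 | (5R,8R)-5-[4-(benzyloxy)-8-methoxynaphthalen-1-yl]-8-[(triisopropylsilyl)oxy]-5,8-dihydronaphthalene-1,4-diyl diacetate | COc1cccc2c(OCc3ccccc3)ccc([C@H]3C=C[C@@H](O[Si](C(C)C)(C(C)C)C(C)C)c4c(OC(C)=O)ccc(OC(C)=O)c43)c12
F6 | step 8 | (5R,8R)-5-[4-(benzyloxy)-8-methoxynaphthalen-1-yl]-8-[(triisopropylsilyl)oxy]-5,6,7,8-tetrahydronaphthalene-1,4-diyl diacetate | COc1cccc2c(OCc3ccccc3)ccc([C@H]3CC[C@@H](O[Si](C(C)C)(C(C)C)C(C)C)c4c(OC(C)=O)ccc(OC(C)=O)c43)c12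
F7 | step 8 | (5R,8R)-5-[4-(benzyloxy)-8-methoxynaphthalen-1-yl]-8-[(triisopropylsilyl)oxy]-5,6,7,8-tetrahydronaphthalene-1,4-diol | COc1cccc2c(OCc3ccccc3)ccc([C@H]3CC[C@@H](O[Si](C(C)C)(C(C)C)C(C)C)c4c(O)ccc(O)c43)c12
F8 | step 5 | ethyl (E)-4-[4-(benzyloxy)-8-methoxynaphthalen-1-yl]but-2-enoate | CCOC(=O)/C=C/Cc1ccc(OCc2ccccc2)c2cccc(OC)c12
F9 | step 5 | (E)-4-[4-(benzyloxy)-8-methoxynaphthalen-1-yl]but-2-en-1-ol | OC/C=C/Cc1ccc(OCc2ccccc2)c2cccc(OC)c12
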